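**Strategy.** The isoflavone is traced back to a chalcone. The feature exploited is that C1' of ring B is bonded to C3 of ring C, while C2 is an oxygen-bound CH between O1 and C3. One oxidative operation moves ring B from the future C2 to the future C3 of an (E)-chalcone and leaves C2 as a dimethyl acetal, which the C8a oxygen later closes. The precursor carries ring A as 3'-methoxy, 2',4'-bis(MOM), 6'-benzyl ether, built from a mirror-symmetric arene with a single acylation site. Of the two oxygens ortho to the ketone only the C8a oxygen is acid-labile, so closure can give the 8-methoxy isomer alone. Ring B carries a benzyl ether.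

Key step: step 7

Assumption: locants C2, C3, C4a, C5–C8a and C1'–C6' are those of the 3-aryl-4H-chromen-4-one core of the target; compounds 10, 12, 13 and 14 are racemic, which is immaterial because 15 and 16 have no stereocentre; MOM cleavage in methanolic HCl is written as methanolysis.

**Route**

Step 1
Reactants: 1 2-methoxybenzene-1,3-diol
Product: 2 2-methoxy-1,3-bis(methoxymethoxy)benzene
Conditions: NaH, MOMCl, THF–DMF, 0 °C to rt
Reagents that add atoms: chloromethyl methyl ether, COCCl
Why: Williamson-type O-alkylation of both phenoxides with the reactive chloromethyl ether should give the bis-acetal, which keeps the mirror symmetry of 1 and later serves as the acid-labile protection of the C7 and C8a oxygens.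

Step 2
Reactants: 2 2-methoxy-1,3-bis(methoxymethoxy)benzene
Product: 4 4-methoxy-3,5-bis(methoxymethoxy)phenol, via aryl pinacol boronate 3 (not isolated)
Conditions: [Ir(OMe)(cod)]2 (cat.), 4,4'-di-tert-butyl-2,2'-bipyridine (cat.), B2pin2, THF, 80 °C; then aq. H2O2, NaOH, 0 °C to rt, neutral work-up
Reagents that add atoms: hydrogen peroxide, OO; bis(pinacolato)diboron, CC1(C)OB(OC1(C)C)B1OC(C)(C)C(C)(C)O1 (its boron stays only in intermediate 3)
Why: Sterically controlled iridium-catalysed C–H borylation (Hartwig–Miyaura type) should take the only ring hydrogen of 2 without an ortho substituent (C5, para to the methoxy group), and basic peroxide oxidation of the C–B bond (1,2-boronate shift) should give the phenol in the same flask.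

Step 3
Reactants: 4 4-methoxy-3,5-bis(methoxymethoxy)phenol
Product: 5 5-(benzyloxy)-2-methoxy-1,3-bis(methoxymethoxy)benzene
Conditions: BnBr, K2CO3, DMF, rt
Reagents that add atoms: benzyl bromide, BrCc1ccccc1
Why: Williamson ether synthesis on the only free phenol places the acid-stable benzyl group on the future C5 oxygen, the ortho oxygen that must not take part in ring closure.

Step 4
Reactants: 5 5-(benzyloxy)-2-methoxy-1,3-bis(methoxymethoxy)benzene
Product: 7 1-[6-(benzyloxy)-3-methoxy-2,4-bis(methoxymethoxy)phenyl]ethan-1-one, via aryllithium 6 (not isolated)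
Conditions: n-BuLi, TMEDA, THF, −78 to −20 °C; then MeC(O)N(OMe)Me, −78 °C to rt; H2O quench
Reagents that add atoms: N-methoxy-N-methylacetamide, CC(=O)N(C)OC; n-butyllithium, [Li]CCCC (its lithium stays only in intermediate 6)
Why: Directed ortho-metalation should take the ring hydrogen between the MOM ether and the benzyl ether, the only kind of ring hydrogen in mirror-symmetric 5 (C4 and C6 are equivalent), and the aryllithium is acylated by the Weinreb amide, whose chelated tetrahedral adduct prevents over-addition (Weinreb ketone synthesis).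

Step 5
Reactants: 8 3-hydroxy-4,5-dimethoxybenzaldehyde
Product: 9 3-(benzyloxy)-4,5-dimethoxybenzaldehyde
Conditions: BnBr, K2CO3, DMF, 60 °C
Reagents that add atoms: benzyl bromide, BrCc1ccccc1
Why: Williamson ether synthesis masks the ring B phenol, which would otherwise be deprotonated in step 6 and oxidised in step 7.

Step 6
Reactants: 7 1-[6-(benzyloxy)-3-methoxy-2,4-bis(methoxymethoxy)phenyl]ethan-1-one; 9 3-(benzyloxy)-4,5-dimethoxybenzaldehyde
Product: 11 (E)-1-[6-(benzyloxy)-3-methoxy-2,4-bis(methoxymethoxy)phenyl]-3-[3-(benzyloxy)-4,5-dimethoxyphenyl]prop-2-en-1-one, via aldol adduct 10 (not isolated)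
Conditions: KOH, EtOH–THF, rt
Reagents that add atoms: none
Why: In this Claisen–Schmidt condensation the methyl ketone enolate adds to the non-enolisable aldehyde and the aldol adduct, whose carbinol stereocentre is transient, should lose water by E1cB elimination to the thermodynamically preferred (E)-enone.

Step 7
Reactants: 11 (E)-1-[6-(benzyloxy)-3-methoxy-2,4-bis(methoxymethoxy)phenyl]-3-[3-(benzyloxy)-4,5-dimethoxyphenyl]prop-2-en-1-one
Product: 12 1-[6-(benzyloxy)-3-methoxy-2,4-bis(methoxymethoxy)phenyl]-2-[3-(benzyloxy)-4,5-dimethoxyphenyl]-3,3-dimethoxypropan-1-one (racemic)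
Conditions: Tl(NO3)3·3H2O, MeOH–CH2Cl2, rt; then aq. NaHCO3
Reagents that add atoms: methanol, CO
Why: Trivalent thallium adds to the enone alkene with the metal on the α-carbon (future C3) and methanol on the benzylic β-carbon (future C2); ring B then bridges to the α-carbon as a phenonium ion and expels monovalent thallium, which forms C3–C1' and breaks C2–C1', and the oxocarbenium ion left at the old β-carbon takes up a second methanol. The closest known reaction type is the oxidative 1,2-aryl migration of 2'-protected chalcones to 2-aryl-3,3-dimethoxypropan-1-ones with Tl(NO3)3 or trivalent iodine reagents in methanol. No ring is closed in this step. The one new stereocentre, the α-carbon, forms without control as a racemate and is erased when C2=C3 appears in step 8. The step needs aryl migration to win over plain 1,2-dimethoxylation of the alkene and over oxidation of ring A: the 4'-methoxy donor of the trioxygenated ring B supports the bridged cation, and ring A is fully etherified and twisted out of conjugation by its two ortho substituents. It also needs the MOM ether on the future O1 to outlast the nitric acid set free, which a short reaction at room temperature and the bicarbonate quench should secure.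

Step 8
Reactants: 12 1-[6-(benzyloxy)-3-methoxy-2,4-bis(methoxymethoxy)phenyl]-2-[3-(benzyloxy)-4,5-dimethoxyphenyl]-3,3-dimethoxypropan-1-one
Product: 15 5-(benzyloxy)-3-[3-(benzyloxy)-4,5-dimethoxyphenyl]-7-hydroxy-8-methoxy-4H-chromen-4-one, via diphenol acetal 13 (not isolated), via 2-methoxyisoflavanone 14 (not isolated)
Conditions: HCl (1.25 M in MeOH), THF, 50 °C
Reagents that add atoms: none
Why: Acid-catalysed methanolysis removes both MOM groups, the C2' phenol (the only free oxygen ortho to the ketone, since the other is benzylated) adds to the oxocarbenium ion from the dimethyl acetal (6-exo-trig closure of ring C, forming O1–C2), and loss of methanol from the 2-methoxyisoflavanone should install the C2=C3 bond and erase the C3 stereocentre.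

Step 9
Reactants: 15 5-(benzyloxy)-3-[3-(benzyloxy)-4,5-dimethoxyphenyl]-7-hydroxy-8-methoxy-4H-chromen-4-one
Product: 16 5,7-dihydroxy-3-(3-hydroxy-4,5-dimethoxyphenyl)-8-methoxy-4H-chromen-4-one (isoirigenin)
Conditions: H2 (1 atm), Pd/C, EtOAc–MeOH, rt
Reagents that add atoms: none
Why: Catalytic hydrogenolysis of the two benzyl aryl ethers (on the C5 and C3' oxygens) should free the last two phenols, and the reaction is stopped once debenzylation is complete so that the C2=C3 bond of the pyranone is kept.

**Compound list**

1 | 2-methoxybenzene-1,3-diol (2-methoxyresorcinol) | COc1c(O)cccc1O | starting material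
2 | 2-methoxy-1,3-bis(methoxymethoxy)benzene | COCOc1cccc(OCOC)c1OC | intermediate
3 | 2-[4-methoxy-3,5-bis(methoxymethoxy)phenyl]-4,4,5,5-tetramethyl-1,3,2-dioxaborolane (formed in the flask, not isolated) | COCOc1cc(B2OC(C)(C)C(C)(C)O2)cc(OCOC)c1OC | intermediate
4 | 4-methoxy-3,5-bis(methoxymethoxy)phenol | COCOc1cc(O)cc(OCOC)c1OC | intermediate
5 | 5-(benzyloxy)-2-methoxy-1,3-bis(methoxymethoxy)benzene | COCOc1cc(OCc2ccccc2)cc(OCOC)c1OC | intermediate
6 | [6-(benzyloxy)-3-methoxy-2,4-bis(methoxymethoxy)phenyl]lithium (formed in the flask, not isolated) | [Li]c1c(OCOC)c(OC)c(OCOC)cc1OCc1ccccc1 | intermediate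
7 | 1-[6-(benzyloxy)-3-methoxy-2,4-bis(methoxymethoxy)phenyl]ethan-1-one | CC(=O)c1c(OCOC)c(OC)c(OCOC)cc1OCc1ccccc1 | intermediate
8 | 3-hydroxy-4,5-dimethoxybenzaldehyde | COc1cc(C=O)cc(O)c1OC | starting material
9 | 3-(benzyloxy)-4,5-dimethoxybenzaldehyde | COc1cc(C=O)cc(OCc2ccccc2)c1OC | intermediate
10 | 1-[6-(benzyloxy)-3-methoxy-2,4-bis(methoxymethoxy)phenyl]-3-[3-(benzyloxy)-4,5-dimethoxyphenyl]-3-hydroxypropan-1-one (racemic; formed in the flask, not isolated) | COCOc1cc(OCc2ccccc2)c(C(=O)CC(O)c2cc(OC)c(OC)c(OCc3ccccc3)c2)c(OCOC)c1OC | intermediate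
11 | (E)-1-[6-(benzyloxy)-3-methoxy-2,4-bis(methoxymethoxy)phenyl]-3-[3-(benzyloxy)-4,5-dimethoxyphenyl]prop-2-en-1-one | COCOc1cc(OCc2ccccc2)c(C(=O)/C=C/c2cc(OC)c(OC)c(OCc3ccccc3)c2)c(OCOC)c1OC | intermediate
12 | 1-[6-(benzyloxy)-3-methoxy-2,4-bis(methoxymethoxy)phenyl]-2-[3-(benzyloxy)-4,5-dimethoxyphenyl]-3,3-dimethoxypropan-1-one (racemic) | COCOc1cc(OCc2ccccc2)c(C(=O)C(C(OC)OC)c2cc(OC)c(OC)c(OCc3ccccc3)c2)c(OCOC)c1OC | intermediate
13 | 1-[6-(benzyloxy)-2,4-dihydroxy-3-methoxyphenyl]-2-[3-(benzyloxy)-4,5-dimethoxyphenyl]-3,3-dimethoxypropan-1-one (racemic; formed in the flask, not isolated) | COc1c(O)cc(OCc2ccccc2)c(C(=O)C(C(OC)OC)c2cc(OC)c(OC)c(OCc3ccccc3)c2)c1O | intermediate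
14 | 5-(benzyloxy)-3-[3-(benzyloxy)-4,5-dimethoxyphenyl]-7-hydroxy-2,8-dimethoxy-2,3-dihydro-4H-chromen-4-one (racemic diastereomer mixture; formed in the flask, not isolated) | COC1Oc2c(OC)c(O)cc(OCc3ccccc3)c2C(=O)C1c1cc(OC)c(OC)c(OCc2ccccc2)c1 | intermediate
15 | 5-(benzyloxy)-3-[3-(benzyloxy)-4,5-dimethoxyphenyl]-7-hydroxy-8-methoxy-4H-chromen-4-one | COc1cc(-c2coc3c(OC)c(O)cc(OCc4ccccc4)c3c2=O)cc(OCc2ccccc2)c1OC | intermediate
16 | 5,7-dihydroxy-3-(3-hydroxy-4,5-dimethoxyphenyl)-8-methoxy-4H-chromen-4-one (isoirigenin) | COc1cc(-c2coc3c(OC)c(O)cc(O)c3c2=O)cc(O)c1OC | target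

**Totals.** Total step count: 9. Longest linear sequence: 8 steps (steps 1–4 and 6–9, from 1).

**Steps most likely to fail**

Step 7. Three processes could divert the reaction.
- The MOM ether ortho to the ketone could be lost early to the nitric acid that the oxidant releases, after which the freed phenol is oxidised or closes onto the enone.
- Ring B could migrate slowly, because its 4'-methoxy group is flanked by two oxygen substituents and is partly twisted out of conjugation, so that plain 1,2-dimethoxylation of the alkene competes.
- The oxidant could attack the electron-rich ring A.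

The thallium salts are also highly toxic and need contained handling. The fallback sets out from 11 and comes back at 15. Nucleophilic epoxidation of 11 (H2O2, NaOH, MeOH–THF, 0 °C; Weitz–Scheffer) should give the trans-epoxy ketone F1 as a racemate. BF3·OEt2 in CH2Cl2 at −20 °C then opens the epoxide at the benzylic carbon and the aroyl group shifts to that carbon (Meinwald-type rearrangement with 1,2-acyl migration), giving the keto aldehyde F2. F2 has the same connectivity as 12, with the formyl carbon as the future C2. Methanolic HCl at 50 °C removes the MOM ethers of F2, closes the C8a oxygen on the aldehyde and dehydrates to 15.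

Step 4. Two processes could lower the outcome.
- The negative charge could move from the aryl carbon to the benzylic CH2 of the neighbouring benzyl ether on warming, followed by [1,2]-Wittig rearrangement.
- The hindered aryllithium could deprotonate the Weinreb amide instead of adding to it, which returns 5.

The fallback sets out from 5 and comes back at 7. Bromination of 5 (NBS, MeCN, 0 °C) can occur at only one kind of ring position and should give the aryl bromide F3. Bromine–lithium exchange (n-BuLi, THF, −78 °C) gives aryllithium 6 within minutes, at a temperature at which charge migration does not compete. Addition to acetaldehyde at −78 °C gives the carbinol F4 (racemic), and Dess–Martin oxidation (CH2Cl2, NaHCO3, rt) returns 7.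

Step 9. The C2=C3 bond of the pyranone could be saturated during or after debenzylation, and the peri benzyl ether on the C5 oxygen could be cleaved incompletely. The fallback sets out from 15 and comes back at 16, with no new compound on the way (F0). BCl3 with pentamethylbenzene as cation scavenger in CH2Cl2 at −78 °C cleaves the two benzyl aryl ethers by Lewis-acid activation without any reducing agent. At that temperature the aryl methyl ethers are expected to stay intact.

**Further compounds**

F1 | step 7 | [6-(benzyloxy)-3-methoxy-2,4-bis(methoxymethoxy)phenyl]{trans-3-[3-(benzyloxy)-4,5-dimethoxyphenyl]oxiran-2-yl}methanone (racemic, one enantiomer drawn) | COCOc1cc(OCc2ccccc2)c(C(=O)[C@@H]2O[C@H]2c2cc(OC)c(OC)c(OCc3ccccc3)c2)c(OCOC)c1OC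
F2 | step 7 | 3-[6-(benzyloxy)-3-methoxy-2,4-bis(methoxymethoxy)phenyl]-2-[3-(benzyloxy)-4,5-dimethoxyphenyl]-3-oxopropanal (racemic, largely enolised) | COCOc1cc(OCc2ccccc2)c(C(=O)C(C=O)c2cc(OC)c(OC)c(OCc3ccccc3)c2)c(OCOC)c1OC
F3 | step 4 | 1-(benzyloxy)-2-bromo-4-methoxy-3,5-bis(methoxymethoxy)benzene | COCOc1cc(OCc2ccccc2)c(Br)c(OCOC)c1OC
F4 | step 4 | 1-[6-(benzyloxy)-3-methoxy-2,4-bis(methoxymethoxy)phenyl]ethan-1-ol (racemic) | CC(O)c1c(OCOC)c(OC)c(OCOC)cc1OCc1ccccc1
F0 | step 9 | none | none
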